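Cedar, the earlier run, shows target rising behind substrate; the flasks asked about differ from it in charge and temperature.

the same everywhere: gas 42 mM (held)

| run | substrate | temperature | remark | time |
|---|---|---|---|---|
| cedar | 0.50 M | 125 °C | run made earlier |  |
| dawn | 1.0 M | 125 °C |  | 20 d |
| spring | 1.0 M | 100 °C |  | 20 d |
| winter | 1.0 M | 150 °C |  | 20 d |
| noon | 1.0 M | 75 °C |  | 20 d |

cedar run (percent of the substrate charged)

| time / d | target / % | substrate / % |
|---|---|---|
| 0.333 | 51 | 15 |
| 0.500 | 70 | 7 |
| 0.833 | 84 | 4 |
| 1.67 | 84 | 4 |
| 2.50 | 83 | 3 |
| 4.00 | 85 | 0 |

(scatter of a reading: 2 percentage points)

- the numbers in the tables scatter by 2 percentage points (one standard deviation)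
- at the start none of the gas is in solution
- the earlier runs do not show what temperature does; that part of a forecast is a guess

- the flask that comes out highest in amount of target, in percent of the substrate charged, or "all alike" when all lie within 1.5 percentage points (dawn / spring / winter / noon / all alike)
- target at the end, in percent of the substrate charged, dawn
- target at the end, in percent of the substrate charged, spring
- target at the end, in percent of the substrate charged, winter
- target at the end, in percent of the substrate charged, noon

1. In cedar at 0.333 d, substrate and target together hold 66.0% of the charge, so an intermediate stands between them and passes into target by a later step.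

2. Target's distance from its plateau of 84% shrinks from 33 percentage points at 0.333 d to 14 points at 0.500 d, so, read as first-order decay, the clearing rate is 5.13 /d, a rough reading that carries the scatter.

3. Multiplying that rate by the 20 d of the flasks gives 103 at 125 °C: the lifetime count, the number of intermediate lifetimes that a run holds. With a large count, target stands at the plateau; with a small one, it is the plateau times the count. This reckoning joins the two ends as plateau times one minus exp(-count).

4. Cedar shows nothing about temperature, so this reckoning guesses a doubling per 10 °C. Noon then lies 5 doublings below cedar, a slowdown of 32.0, which leaves a count of 3.21 and, on cedar's final 85%, target near 81.6%. Spring, under 3 doublings down, keeps a count above 12.8 and sits at its plateau.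

5. The doubling step is the weak link, and the formula is steep there: 7 doublings leave a count of 0.802 and target near 46.9%, so both figures for noon are estimates resting on a guessed step, and they bound nothing.

The forecast names spring as highest, with dawn 80%, spring 81%, winter 73% and noon 58% (range 30% to 82%), the last below this reckoning's first figure, on the grounds of “leaving intermediate unconverted”.

The flasks give dawn 76.3%, spring 83.3%, winter 67.3% and noon 33.3%, so spring stands highest.

    gas ⇌ reagent, rate k1*(csat - [reagent]) (kL = 0.00269 /s)
    2 reagent → homo dimer (k = 9.54 × 10⁻⁵ /M/s, Ea = 93.0 kJ/mol)
    substrate + reagent → intermediate + by-product (k = 3.58 × 10⁻⁴ /M/s, Ea = 75.0 kJ/mol)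
    substrate + by-product → side product (k = 8.03 × 10⁻⁶ /M/s, Ea = 98.0 kJ/mol)
    intermediate → target (k = 5.85 × 10⁻⁶ /s, Ea = 123 kJ/mol)
    (constants at 100 °C)

Spring has come to rest: left to 200 d, it still holds 83.3% target. Noon has not: at 20.0 d, intermediate, its resting state, still holds 55.0%, and the share of target in target plus intermediate gives a count of 0.474, below the 3.21 reckoned. The same reading on noon's neighbour at 90 °C, with target 81.9% and intermediate 3.64%, gives 3.16. Left to 200 d, noon holds intermediate at 0.282%, and target climbs to 88.4%.

(All runs were generated by integration with constants of no real substance, and the scatter is random.)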